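Compound numbers 1–25 are those of the steps and the compound list below: 1–11 belong to the ring D/E half, 12–19 to the ring A half, 20–25 to assembly and endgame. TBS = tert-butyldimethylsilyl, Bn = benzyl. Locants of the target are used throughout: chromone O1, C2, C3, C4, C4a, C5–C8, C8a; second benzene ring C1'–C6'; dihydropyran carbons C2''–C4''.

## Analysis of the target

The target (25) is a hexacyclic coumaronochromone. A chromen-4-one (benzo ring A, C4a–C8a, and pyranone ring C, O1–C4) shares its C2–C3 bond with a furan, which is fused to a second benzene ring D (C1' on C3, C2' on the furan oxygen). Ring A is fully substituted: a chelated 5-OH, a 6-methyl group and a 2,2-dimethyl-2H-pyran (ring F) fused through O7 and C8. Ring D carries 5'-OH, one hydrogen (C6') and a 2,2-dimethyl-3,4-dihydro-2H-pyran (ring E) fused through O4' and C3'. The only stereocentres are the adjacent carbinol carbons C3''(R) and C4''(S) of ring E, a trans-diol; C4'' is benzylic and lies between two oxygen-bearing aromatic carbons, so it can ionise and epimerise under acid. Further sensitive sites are C2 (two oxygens, a vinylogous carbonate carbon open to nucleophiles), the chromene double bond of ring F (acid, hydrogenation) and three phenols of different acidity. The difficulty is mostly regiochemical: the three oxygens of ring A take three different roles with the methyl at C6 and not C8, ring F must be angular, and the halves must join as a coumaronochromone and not as the isomeric coumestan. The strategy rests on C2 carrying both O1 and the furan oxygen: C2, C3 and ring D together are a benzofuran-2(3H)-one, separated from a ring A 2-haloaroyl unit only by the C3–C4 and O1–C8a bonds.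

## Retrosynthetic reasoning

**Silyl ethers (25 to 24).** 5'-OH and the diol are carried as TBS ethers, so 25 is traced to 24. The last forward step is then a non-basic fluoride cleavage, which respects C2 and the benzylic C4''.

**Ring F (24 to 23 to 22 and 2).** Ring F is cut at the bond from C8 to its vinyl carbon and at the O7–C(quaternary) bond, giving propargyl ether 23 and then diphenol 22 with chloride 2. Cutting this ring last keeps the sensitive alkene out of the hydrogenolysis and the metal-mediated steps. The forward Claisen cascade can only finish at C8 because C6 bears the methyl, and only 7-OH is free of the hydrogen bond to C4=O.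

**Benzyl ethers (22 to 21).** The ring A phenols are masked as benzyl ethers. They tolerate acylation, base and copper and leave by hydrogenolysis without touching silyl ethers.

**Ring C (21 to 11 and 19, through 20).** The central cut removes the C3–C4 and O1–C8a bonds. It is placed in ring C and not in the furan because the furan oxygen and C2 are then already present at the right oxidation level in lactone 11. C4 arrives as the acyl carbon of 19, and the bromine of 19 marks the carbon that receives O1. Forward, the enolate of 11 must be acylated on carbon (giving 20) and the enol oxygen must then displace bromide. A chelation argument cannot be applied to the simple lactone enolate, which has a single carbonyl oxygen; C-selectivity therefore has to come from the stability of the chelated C-acyl product and from acyl transfer of any O-acyl isomer.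

**Ring A half (19 back to 12).** Acid chloride 19 comes from acid 18 and aldehyde 17, and 17 from the symmetrical dibenzyl ether 16, whose two free positions are equivalent, so formylation needs no regiocontrol. 16 is reached from 15 and 14. The bromine of 14 is meta to both oxygens, a position electrophilic bromination would not reach; it is placed by sterically controlled C–H borylation of 12 (through 13) and bromodeboronation.

**Lactone (11 to 8 and 9, through 10).** 11 is cut at the bond between its CH2 and ring D and at the lactone C–O bond, giving quinone 8 and the two-carbon nucleophile 9. In 8 the ring oxygen turns the neighbouring carbonyl into a vinylogous ester, so the conjugate addition is directed to the carbon para to that oxygen. The silyl group of 9 ends on the oxygen that must stay protected, and the other oxygen is left free to lactonise.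

**Ring E half (8 back to 1 and 2).** Quinone 8 comes from dimethyl ether 7 by oxidative demethylation, 7 from trans-diol 6, and 6 from epoxide 5 by invertive opening at C4. 5 is the asymmetric epoxidation product of chromene 4, a member of the substrate class on which this epoxidation is most reliable. 4 follows from propargyl ether 3, made from phenol 1 and chloride 2; the methoxy group of 1 blocks one ortho position, so the Claisen cascade has a single outcome.

## Alternatives that were turned down

**Alternative 1:** The furan is disconnected at C3–C1' and C2–O(furan). This leaves a complete ring A/C/F half with a leaving amine at C2, the 2-morpholinochromone A2, and the quinone diacetate A3 (the acetate analogue of 8).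

- Forward key step: C3 of A2 adds to the free quinone carbon para to the ring oxygen of A3, the adduct aromatises, and the new hydroxyl next to the bond closes on C2 with loss of the amine. This gives the target diacetate A1.
- For: it is the most convergent plan. One step makes the whole hexacycle from two finished halves, without phenol protection or a transition metal, and it uses the same electronic bias of the quinone as step 7.
- Against:
  - A quinone is also an oxidant; the hydroquinone adduct and the electron-rich chromene of A2 can be oxidised by unreacted A3.
  - Closure with loss of the amine competes with retention of nitrogen, as in related enamine–quinone condensations.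
  - C3 of A2 is a weakly nucleophilic vinylogous carbamate carbon facing a hindered, donor-substituted quinone.
  - The free hydroquinone hydroxyl ortho to the benzylic acetate invites an ortho-quinone methide and loss of C4'' integrity.
  - The final deacetylation needs a base that can attack C2.
  - Making A2 by closing a chromone on a 2,4,6-trioxygenated ring brings back the 6-methyl against 8-methyl question.
- Comparison: on step economy and convergence this alternative is stronger. The chosen route offers bond formations of unambiguous polarity, no quinone present once the halves are joined, and ring A regiochemistry fixed by a bromine atom.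

**Alternative 2:** Ring E is disconnected at C3''–C4''.

- Forward key step: a chiral triazolium-derived carbene converts the aryl aldehyde of dialdehyde A5 into its acyl anion equivalent, which adds to the tethered α-aryloxy aldehyde. The product is hydroxy ketone A4; a hydroxyl-directed reduction would then give the trans-diol.
- For: C3'' is set by a catalyst and C4'' by hydride delivery from the C3'' oxygen, so the trans relation does not depend on substitution at an electron-rich benzylic carbon. On this point it is stronger than step 4 of the chosen route.
- Against: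
  - It solves only ring E and says nothing on how the two halves are joined.
  - The doubly ortho-substituted aryl aldehyde must be the donor; if the aliphatic aldehyde takes that role the isomeric 4-hydroxychroman-3-one results.
  - The α-hydroxy ketone can racemise through its enediol under the basic carbene conditions.
  - A5 requires O-alkylation of a hindered phenol at a tertiary carbon.
  - One more step (the reduction) is needed to reach the diol.
- Comparison: the chosen route reaches the same diol in four steps from 1. The directed reduction idea is kept as the fallback for step 4.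

**Alternative 3:** Ring E is disconnected at O–C2''.

- Forward key step: under a titanium alkoxide the phenol of epoxy carbinol A7 opens the epoxide at its tertiary carbon (6-endo). This gives diol A6, which is the same compound as 6.
- For: neither stereocentre is touched in the ring closure, since the attacked carbon is not stereogenic. The benzylic carbinol is never a leaving group, which makes this stronger than the chosen route in stereochemical fidelity.
- Against:
  - A7 needs an enantioenriched aryl allylic carbinol and then a diastereoselective epoxidation, so it takes more steps than epoxidation of chromene 4.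
  - A free phenol ortho to an electron-rich benzylic carbinol under a Lewis acid can ionise to a quinone methide.
  - 5-exo attack at the secondary epoxide carbon competes.
  - Like alternative 2, it ends at an early intermediate of the chosen route and leaves the central problem open.
- Comparison: the chosen route offers brevity, through asymmetric epoxidation of a favourable substrate class.

Key step: step 14

Assumption: the (R,R)-configured manganese salen catalyst is taken to give the (3R,4R)-epoxide, as with 2,2-dimethylchromenes in general; if the 5-methoxy group reversed the sense, the antipodal catalyst would be used. Compound 9 is taken to be a commercial reagent.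

## Route

Step 1
Reactants: 1 2,5-dimethoxyphenol; 2 3-chloro-3-methylbut-1-yne
Product: 3 1,4-dimethoxy-2-[(2-methylbut-3-yn-2-yl)oxy]benzene
Conditions: DBU, CuCl2 (cat.), MeCN, 0 °C to rt
Reagents that add atoms: none
Why: Copper-catalysed O-propargylation of a phenol by a tertiary propargylic chloride through a copper acetylide/allenylidene electrophile; the amidine base is non-nucleophilic and the tertiary centre rules out direct SN2 side reactions.

Step 2
Reactants: 3 1,4-dimethoxy-2-[(2-methylbut-3-yn-2-yl)oxy]benzene
Product: 4 5,8-dimethoxy-2,2-dimethyl-2H-chromene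
Conditions: N,N-diethylaniline, 180 °C
Reagents that add atoms: none
Why: Aryl propargyl ether Claisen rearrangement followed by 1,5-hydrogen shift and oxa-6π electrocyclisation. One ortho position is blocked by methoxy, so only the other is attacked and a single chromene should form.

Step 3
Reactants: 4 5,8-dimethoxy-2,2-dimethyl-2H-chromene
Product: 5 (3R,4R)-3,4-epoxy-5,8-dimethoxy-2,2-dimethylchromane
Conditions: (R,R)-N,N'-bis(3,5-di-tert-butylsalicylidene)-1,2-cyclohexanediaminomanganese chloride (cat.), 4-phenylpyridine N-oxide, aq NaOCl (pH 11.3), CH2Cl2, 0 °C; filtration through basic alumina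
Reagents that add atoms: sodium hypochlorite, [Na+].[O-]Cl
Why: Jacobsen epoxidation; cis-alkenes conjugated to an arene and carrying a gem-dimethyl group are its best substrate class. Both stereocentres are set at once by catalyst control (side-on approach of the alkene to the oxomanganese species over the diamine backbone), and the cis ring fusion follows from the mechanism. The acid-labile epoxide is not chromatographed on silica.

Step 4
Reactants: 5 (3R,4R)-3,4-epoxy-5,8-dimethoxy-2,2-dimethylchromane
Product: 6 (3R,4S)-5,8-dimethoxy-2,2-dimethylchromane-3,4-diol (trans)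
Conditions: KOH, DMSO/H2O, 70 °C
Reagents that add atoms: water, O
Why: SN2 opening of the epoxide by hydroxide at the benzylic C4 (C3 is shielded by the adjacent quaternary carbon) inverts C4 and leaves C3 untouched, which gives the trans (3R,4S)-diol. Basic conditions are chosen to avoid the benzylic cation that the two ortho oxygens would stabilise under acid.

Step 5
Reactants: 6 (3R,4S)-5,8-dimethoxy-2,2-dimethylchromane-3,4-diol
Product: 7 (3R,4S)-3,4-bis(tert-butyldimethylsilyloxy)-5,8-dimethoxy-2,2-dimethylchromane
Conditions: TBSOTf, 2,6-lutidine, CH2Cl2, 0 °C to rt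
Reagents that add atoms: tert-butyldimethylsilyl trifluoromethanesulfonate, CC(C)(C)[Si](C)(C)OS(=O)(=O)C(F)(F)F
Why: Silylation with the silyl triflate is needed for the hindered C3 hydroxyl beside the gem-dimethyl group; the hindered pyridine base keeps the medium non-acidic, so the electron-rich benzylic ether should not ionise.

Step 6
Reactants: 7 (3R,4S)-3,4-bis(tert-butyldimethylsilyloxy)-5,8-dimethoxy-2,2-dimethylchromane
Product: 8 (3R,4S)-3,4-bis(tert-butyldimethylsilyloxy)-2,2-dimethyl-3,4-dihydro-2H-chromene-5,8-dione
Conditions: (NH4)2Ce(NO3)6, MeCN/H2O, 0 °C, short reaction time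
Reagents that add atoms: water, O
Why: Oxidative demethylation of a 1,4-dimethoxyarene to the p-quinone by tetravalent cerium (arene radical cation, water attack at the two ipso carbons, loss of methanol). Secondary silyl ethers should survive the brief cold treatment, and the stereocentres are not involved.

Step 7
Reactants: 8 (3R,4S)-3,4-bis(tert-butyldimethylsilyloxy)-2,2-dimethyl-3,4-dihydro-2H-chromene-5,8-dione; 9 1-(tert-butyldimethylsilyloxy)-1-methoxyethene
Product: 11 5-(tert-butyldimethylsilyloxy)benzofuran-2(3H)-one fused at C6–C7 to the (3R,4S)-3,4-bis(tert-butyldimethylsilyloxy)-2,2-dimethyl-3,4-dihydro-2H-pyran ring (pyran oxygen on C6; pyran C4 on C7), via hydroxy ester 10 (not isolated)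
Conditions: MeCN, −20 °C to rt; then PPTS (cat.), toluene, 4 Å molecular sieves, 80 °C
Reagents that add atoms: none
Why: Mukaiyama–Michael addition of a ketene silyl acetal to a p-quinone: the ring oxygen makes the C5 carbonyl a vinylogous ester, so the C8 carbonyl is the acceptor and the nucleophile enters at C6, para to the ring oxygen. The silyl group moves to O8 and aromatisation leaves O5–H free next to the new CH2CO2Me arm; mild acid then closes the five-membered lactone with loss of methanol. The monosilylated hydroquinone cannot be re-oxidised by unreacted quinone, which should prevent double addition.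

Step 8
Reactants: 12 2,6-dimethoxytoluene
Product: 14 5-bromo-1,3-dimethoxy-2-methylbenzene, via aryl boronate 13 (not isolated)
Conditions: [Ir(OMe)(cod)]2 (cat.), 4,4'-di-tert-butyl-2,2'-bipyridine, B2pin2, THF, 80 °C; then CuBr2, MeOH/H2O, 80 °C
Reagents that add atoms: bis(pinacolato)diboron, CC1(C)OB(OC1(C)C)B1OC(C)(C)C(C)(C)O1 (boron carried by 13 only); copper dibromide, [Cu+2].[Br-].[Br-]
Why: Iridium-catalysed C–H borylation is sterically controlled and takes the only ring position with no ortho substituent, para to the methyl group. Copper-mediated bromodeboronation then puts bromine meta to both oxygens.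

Step 9
Reactants: 14 5-bromo-1,3-dimethoxy-2-methylbenzene
Product: 15 5-bromo-2-methylbenzene-1,3-diol
Conditions: BBr3, CH2Cl2, −78 °C to rt; then H2O
Reagents that add atoms: none
Why: Lewis-acid cleavage of aryl methyl ethers (bromide attacks the methyl group of the boron-complexed ether); the aryl bromide is inert.

Step 10
Reactants: 15 5-bromo-2-methylbenzene-1,3-diol
Product: 16 1,3-bis(benzyloxy)-5-bromo-2-methylbenzene
Conditions: BnBr, K2CO3, DMF, rt
Reagents that add atoms: benzyl bromide, BrCc1ccccc1
Why: Williamson ether synthesis on both phenols.

Step 11
Reactants: 16 1,3-bis(benzyloxy)-5-bromo-2-methylbenzene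
Product: 17 2,4-bis(benzyloxy)-6-bromo-3-methylbenzaldehyde
Conditions: POCl3, DMF, 70 °C; then H2O
Reagents that add atoms: N,N-dimethylformamide, CN(C)C=O (formyl carbon); water, O (formyl oxygen, on hydrolysis)
Why: Vilsmeier–Haack formylation; the two free ring positions are equivalent, each ortho to one benzyloxy group and para to the other, so the regiochemistry is fixed. The aldehyde ends between bromine and benzyloxy, as the acyl carbon of the later chromone requires.

Step 12
Reactants: 17 2,4-bis(benzyloxy)-6-bromo-3-methylbenzaldehyde
Product: 18 2,4-bis(benzyloxy)-6-bromo-3-methylbenzoic acid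
Conditions: NaClO2, NaH2PO4, 2-methylbut-2-ene, t-BuOH/THF/H2O, rt
Reagents that add atoms: sodium chlorite, [Na+].[O-]Cl=O
Why: Pinnick oxidation; the alkene scavenges hypochlorous acid so that the electron-rich ring is not chlorinated.

Step 13
Reactants: 18 2,4-bis(benzyloxy)-6-bromo-3-methylbenzoic acid
Product: 19 2,4-bis(benzyloxy)-6-bromo-3-methylbenzoyl chloride (the same compound named from the other side is 4,6-bis(benzyloxy)-2-bromo-5-methylbenzoyl chloride)
Conditions: (COCl)2, DMF (cat.), CH2Cl2, 0 °C to rt; used crude
Reagents that add atoms: oxalyl chloride, O=C(Cl)C(=O)Cl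
Why: Acid chloride formation through the catalytic chloroiminium species under neutral conditions, which should keep the ortho benzyl ether intact.

Step 14
Reactants: 11 silyloxy benzofuranone (as in step 7); 19 2,4-bis(benzyloxy)-6-bromo-3-methylbenzoyl chloride
Product: 21 5,7-bis(benzyloxy)-6-methylbenzofuro[2,3-b]chromen-4-one core carrying 5'-OTBS and the (3''R,4''S)-3'',4''-bis(TBSO)-2'',2''-dimethyldihydropyran on C3'/C4' (C8 unsubstituted), via enol ketone 20 (not isolated)
Conditions: MgCl2, Et3N, DMAP (cat.), MeCN/CH2Cl2, 0 °C to rt; then, without purification, copper iodide CuI (cat.), 1,10-phenanthroline, K3PO4, dioxane, 90 °C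
Reagents that add atoms: none
Why: Soft enolisation of 11 (MgCl2, Et3N) gives the aromatic 2-oxidobenzofuran enolate, which is acylated by 19; any O-acyl isomer is returned to carbon by DMAP-mediated acyl transfer (Black-type rearrangement), because only the C-acyl product forms a six-membered magnesium chelate, and its acidity (it stays enolised as 20) stops a second acylation. In the second stage monovalent copper inserts into the aryl C–Br bond, helped by the ortho carbonyl, the enolate oxygen on C2 binds copper, and reductive elimination forms the O1–C8a bond. The closest known reaction type is C-acylation of cyclic 1,3-dicarbonyl, lactam or lactone enolates by 2-haloaroyl chlorides followed by intramolecular copper-catalysed O-arylation to fused chromones. The pyranone closes in a six-membered mode at the aromatic carbon (formally 6-exo, the C–Br bond lying outside the new ring); the ketone oxygen would have to close a four-membered ring and C3 a three-membered one, so only the lactone-derived oxygen can be arylated. No stereocentre is formed, and C3'' and C4'' are remote from both new bonds. The bromine fixes the regiochemistry on ring A: O1 lands on the carbon next to C8–H, so the methyl group must be at C6. Because C4 arrives as an acyl carbon, the coumestan connectivity cannot arise. Anhydrous K3PO4 in dioxane is chosen to spare the aryl silyl ether and the lactone.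

Step 15
Reactants: 21 bis(benzyl) ether (as in step 14)
Product: 22 5,7-dihydroxy-6-methyl coumaronochromone tris(TBS) ether
Conditions: H2 (1 atm), 10% Pd/C, EtOAc, rt
Reagents that add atoms: none
Why: Hydrogenolysis of two aryl benzyl ethers. The C2=C3 bond belongs to the aromatic furan and the hindered benzylic silyl ether should not be cleaved at one atmosphere in a non-protic solvent.

Step 16
Reactants: 22 5,7-dihydroxy-6-methyl coumaronochromone tris(TBS) ether; 2 3-chloro-3-methylbut-1-yne
Product: 23 7-O-(2-methylbut-3-yn-2-yl) ether of 22
Conditions: DBU, CuCl2 (cat.), MeCN, 0 °C to rt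
Reagents that add atoms: none
Why: Copper-catalysed O-propargylation; 7-OH is the most acidic phenol (para to the carbonyl), whereas 5-OH is held in a hydrogen bond to C4=O and the ring D phenol is silylated, so a single ether should form.

Step 17
Reactants: 23 7-O-(2-methylbut-3-yn-2-yl) ether
Product: 24 tris(TBS) ether of the target (5'-O, 3''-O, 4''-O)
Conditions: N,N-diethylaniline, 190 °C
Reagents that add atoms: none
Why: Propargyl Claisen rearrangement, 1,5-hydrogen shift and oxa-6π ring closure; C6 carries the methyl group, so a shift to that carbon can only revert and the cascade ends at C8, giving the angular chromene.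

Step 18
Reactants: 24 tris(TBS) ether of the target
Product: 25 target, (3''R,4''S)-configured trans-diol
Conditions: HF·pyridine, THF/pyridine, 0 °C to rt
Reagents that add atoms: none
Why: Fluoride cleavage of one aryl and two secondary silyl ethers, driven by Si–F bond formation. The buffered reagent is neither basic nor strongly acidic, which spares C2, the chromene and the benzylic carbinol, so both stereocentres are kept.

## Compound list

1 | 2,5-dimethoxyphenol | COc1ccc(OC)c(O)c1 | starting material
2 | 3-chloro-3-methylbut-1-yne | CC(C)(Cl)C#C | starting material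
3 | 1,4-dimethoxy-2-[(2-methylbut-3-yn-2-yl)oxy]benzene | COc1ccc(OC)c(OC(C)(C)C#C)c1 | intermediate
4 | 5,8-dimethoxy-2,2-dimethyl-2H-chromene | COc1ccc(OC)c2OC(C)(C)C=Cc12 | intermediate
5 | (3R,4R)-3,4-epoxy-5,8-dimethoxy-2,2-dimethylchromane | COc1ccc(OC)c2OC(C)(C)[C@@H]3O[C@@H]3c12 | intermediate
6 | (3R,4S)-5,8-dimethoxy-2,2-dimethylchromane-3,4-diol | COc1ccc(OC)c2c1[C@H](O)[C@@H](O)C(C)(C)O2 | intermediate
7 | (3R,4S)-3,4-bis(tert-butyldimethylsilyloxy)-5,8-dimethoxy-2,2-dimethylchromane | COc1ccc(OC)c2c1[C@H](O[Si](C)(C)C(C)(C)C)[C@@H](O[Si](C)(C)C(C)(C)C)C(C)(C)O2 | intermediate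
8 | (3R,4S)-3,4-bis(tert-butyldimethylsilyloxy)-2,2-dimethyl-3,4-dihydro-2H-chromene-5,8-dione | O=C1C=CC(=O)C2=C1[C@H](O[Si](C)(C)C(C)(C)C)[C@@H](O[Si](C)(C)C(C)(C)C)C(C)(C)O2 | intermediate
9 | 1-(tert-butyldimethylsilyloxy)-1-methoxyethene | C=C(OC)O[Si](C)(C)C(C)(C)C | starting material
10 | methyl 2-[(3R,4S)-3,4,8-tris(tert-butyldimethylsilyloxy)-5-hydroxy-2,2-dimethylchroman-6-yl]acetate | COC(=O)Cc1cc(O[Si](C)(C)C(C)(C)C)c2OC(C)(C)[C@H](O[Si](C)(C)C(C)(C)C)[C@@H](O[Si](C)(C)C(C)(C)C)c2c1O | intermediate (not isolated)
11 | 5-(tert-butyldimethylsilyloxy)benzofuran-2(3H)-one fused at C6–C7 to the (3R,4S)-3,4-bis(tert-butyldimethylsilyloxy)-2,2-dimethyl-3,4-dihydro-2H-pyran ring | O=C1Cc2cc(O[Si](C)(C)C(C)(C)C)c3c(c2O1)[C@H](O[Si](C)(C)C(C)(C)C)[C@@H](O[Si](C)(C)C(C)(C)C)C(C)(C)O3 | intermediate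
12 | 2,6-dimethoxytoluene | COc1cccc(OC)c1C | starting material
13 | 2-(3,5-dimethoxy-4-methylphenyl)-4,4,5,5-tetramethyl-1,3,2-dioxaborolane | COc1cc(B2OC(C)(C)C(C)(C)O2)cc(OC)c1C | intermediate (not isolated)
14 | 5-bromo-1,3-dimethoxy-2-methylbenzene | COc1cc(Br)cc(OC)c1C | intermediate
15 | 5-bromo-2-methylbenzene-1,3-diol | Cc1c(O)cc(Br)cc1O | intermediate
16 | 1,3-bis(benzyloxy)-5-bromo-2-methylbenzene | Cc1c(OCc2ccccc2)cc(Br)cc1OCc1ccccc1 | intermediate
17 | 2,4-bis(benzyloxy)-6-bromo-3-methylbenzaldehyde | O=Cc1c(Br)cc(OCc2ccccc2)c(C)c1OCc1ccccc1 | intermediate
18 | 2,4-bis(benzyloxy)-6-bromo-3-methylbenzoic acid | O=C(O)c1c(Br)cc(OCc2ccccc2)c(C)c1OCc1ccccc1 | intermediate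
19 | 2,4-bis(benzyloxy)-6-bromo-3-methylbenzoyl chloride | O=C(Cl)c1c(Br)cc(OCc2ccccc2)c(C)c1OCc1ccccc1 | intermediate
20 | [2,4-bis(benzyloxy)-6-bromo-3-methylphenyl] ketone of the 2-hydroxybenzofuran-3-yl enol form of 11 (3-aroyl lactone, drawn as the enol) | O=C(c1c(O)oc2c1cc(O[Si](C)(C)C(C)(C)C)c1OC(C)(C)[C@H](O[Si](C)(C)C(C)(C)C)[C@@H](O[Si](C)(C)C(C)(C)C)c21)c1c(Br)cc(OCc2ccccc2)c(C)c1OCc1ccccc1 | intermediate (not isolated)
21 | 5,7-bis(benzyloxy)-6-methylbenzofuro[2,3-b]chromen-4-one core, 5'-OTBS, (3''R,4''S)-bis(TBSO)-dimethyldihydropyran on C3'/C4' | O=c1c2c(OCc3ccccc3)c(C)c(OCc3ccccc3)cc2oc2oc3c4[C@H](O[Si](C)(C)C(C)(C)C)[C@@H](O[Si](C)(C)C(C)(C)C)C(C)(C)Oc4c(O[Si](C)(C)C(C)(C)C)cc3c12 | intermediate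
22 | 5,7-dihydroxy analogue of 21 | O=c1c2c(O)c(C)c(O)cc2oc2oc3c4[C@H](O[Si](C)(C)C(C)(C)C)[C@@H](O[Si](C)(C)C(C)(C)C)C(C)(C)Oc4c(O[Si](C)(C)C(C)(C)C)cc3c12 | intermediate
23 | 7-O-(2-methylbut-3-yn-2-yl) ether of 22 | O=c1c2c(O)c(C)c(OC(C)(C)C#C)cc2oc2oc3c4[C@H](O[Si](C)(C)C(C)(C)C)[C@@H](O[Si](C)(C)C(C)(C)C)C(C)(C)Oc4c(O[Si](C)(C)C(C)(C)C)cc3c12 | intermediate
24 | 5',3'',4''-tris(TBS) ether of the target | O=c1c2c(O)c(C)c3OC(C)(C)C=Cc3c2oc2oc3c4[C@H](O[Si](C)(C)C(C)(C)C)[C@@H](O[Si](C)(C)C(C)(C)C)C(C)(C)Oc4c(O[Si](C)(C)C(C)(C)C)cc3c12 | intermediate
25 | target, CNP0351839.1 | Cc1c2c(c3oc4oc5c6c(c(O)cc5c4c(=O)c3c1O)OC(C)(C)[C@H](O)[C@H]6O)C=CC(C)(C)O2 | target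

## Step count and least certain steps

Total: 18 steps. Longest linear sequence: 12 steps from 1 (steps 1–7, then 14–18). The ring A branch adds 6 steps (8–13) and is 11 steps in line to the target.

**Step 14 (key step).** The acid chloride 19 is flanked by bromine and a benzyloxy group, so the acylation may go to the enolate oxygen, occur twice, or stall. In the hot basic copper stage the aryl silyl ether may be lost or the lactone opened by traces of water. Fallback, from 11 and the aldehyde 17 already on the route: the lithium enolate of 11 (LiN(SiMe3)2, THF, −78 °C) is added to 17, which cannot react at oxygen. This aldol addition should give the β-hydroxy lactone F1 as a mixture of diastereomers at two centres that the next operation removes. Oxidation with Dess–Martin periodinane gives enol ketone 20, which is closed with CuI as in step 14, returning to the route at 21.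

**Step 7.** The electron-rich ketene acetal may transfer an electron to the quinone, which would lead to reduction and O-silylation in place of C–C bond formation. Addition at C7 is possible if the alkyl substituent counts for more than expected. During lactonisation the free phenol next to the benzylic silyl ether could open a quinone methide pathway and erode C4''. Fallback, from 8, with the new bond made by an aromatic Claisen rearrangement:
- Reduction of 8 (Na2S2O4, EtOAc/H2O) gives hydroquinone F2.
- The less hindered hydroxyl next to the ring oxygen is silylated (TBSCl, imidazole, DMF, 0 °C) to give monosilyl ether F3.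
- The remaining phenol is allylated (allyl bromide, K2CO3, acetone) to allyl ether F4.
- Heating (N,N-diethylaniline, lowest workable temperature) moves the allyl group to the only free ortho carbon, giving allyl phenol F5.
- Ozonolysis (O3, CH2Cl2, −78 °C; then PPh3) gives an aldehyde that closes to lactol F6.
- Oxidation with Ag2CO3 on Celite returns to the route at 11.

**Step 4.** Stereospecificity may be lost if the epoxide ionises to the benzylic cation, which two ortho oxygens stabilise, so that water adds on both faces. The peri methoxy group may also slow the SN2 attack. Fallback, from 5: hydrolysis in dilute aqueous H2SO4/acetone gives 6 together with its C4 epimer, the cis-diol F7; both have the same C3 configuration. The mixture is oxidised at the benzylic carbinol (DDQ, dioxane, rt) to the single hydroxy ketone F8. Hydroxyl-directed reduction with Me4NBH(OAc)3 (MeCN/AcOH, −20 °C) delivers hydride to C4 from the face of the C3 oxygen and returns to the route at 6.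

**Step 17 (and step 16 before it).** The [3,3] shift onto the electron-poor chromone ring needs about 190 °C, and the substrate may decompose over hours at that temperature at the benzylic silyl ether or at C2. One step earlier, O-alkylation of the 7-hydroxyl beside the methyl group may be sluggish. Fallback, from 22: condensation with 3-methylbut-2-enal (ethylenediammonium diacetate, toluene, 100 °C) forms the chromene by aldol-type attack of C8, dehydration and oxa-6π ring closure. With C6 blocked only the angular ring can form; this returns to the route at 24 in one step and makes no new compound.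

## Further compounds

F1 | step 14 | 3-{[2,4-bis(benzyloxy)-6-bromo-3-methylphenyl](hydroxy)methyl} derivative of lactone 11 (diastereomer mixture) | O=C1C(C(O)c2c(Br)cc(OCc3ccccc3)c(C)c2OCc2ccccc2)c2cc(O[Si](C)(C)C(C)(C)C)c3c(c2O1)[C@H](O[Si](C)(C)C(C)(C)C)[C@@H](O[Si](C)(C)C(C)(C)C)C(C)(C)O3
F2 | step 7 | (3R,4S)-3,4-bis(tert-butyldimethylsilyloxy)-2,2-dimethylchromane-5,8-diol | Oc1ccc(O)c2c1[C@H](O[Si](C)(C)C(C)(C)C)[C@@H](O[Si](C)(C)C(C)(C)C)C(C)(C)O2
F3 | step 7 | (3R,4S)-3,4,8-tris(tert-butyldimethylsilyloxy)-2,2-dimethylchroman-5-ol | Oc1ccc(O[Si](C)(C)C(C)(C)C)c2c1[C@H](O[Si](C)(C)C(C)(C)C)[C@@H](O[Si](C)(C)C(C)(C)C)C(C)(C)O2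
F4 | step 7 | (3R,4S)-5-(allyloxy)-3,4,8-tris(tert-butyldimethylsilyloxy)-2,2-dimethylchromane | C=CCOc1ccc(O[Si](C)(C)C(C)(C)C)c2c1[C@H](O[Si](C)(C)C(C)(C)C)[C@@H](O[Si](C)(C)C(C)(C)C)C(C)(C)O2
F5 | step 7 | (3R,4S)-6-allyl-3,4,8-tris(tert-butyldimethylsilyloxy)-2,2-dimethylchroman-5-ol | C=CCc1cc(O[Si](C)(C)C(C)(C)C)c2OC(C)(C)[C@H](O[Si](C)(C)C(C)(C)C)[C@@H](O[Si](C)(C)C(C)(C)C)c2c1O
F6 | step 7 | lactol corresponding to 11 (2-hydroxy-2,3-dihydrobenzofuran, anomer mixture) | OC1Cc2cc(O[Si](C)(C)C(C)(C)C)c3c(c2O1)[C@H](O[Si](C)(C)C(C)(C)C)[C@@H](O[Si](C)(C)C(C)(C)C)C(C)(C)O3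
F7 | step 4 | (3R,4R)-5,8-dimethoxy-2,2-dimethylchromane-3,4-diol (cis) | COc1ccc(OC)c2c1[C@@H](O)[C@@H](O)C(C)(C)O2
F8 | step 4 | (S)-3-hydroxy-5,8-dimethoxy-2,2-dimethylchroman-4-one | COc1ccc(OC)c2c1C(=O)[C@@H](O)C(C)(C)O2
F0 | step 17 | none | none
A1 | alternative 1 | 3'',4''-diacetate of the target | O=c1c2c(O)c(C)c3OC(C)(C)C=Cc3c2oc2oc3c4[C@H](OC(C)=O)[C@@H](OC(C)=O)C(C)(C)Oc4c(O)cc3c12
A2 | alternative 1 | 5-hydroxy-6,8,8-trimethyl-2-(morpholin-4-yl)-4H,8H-pyrano[2,3-h]chromen-4-one | O=c1cc(N2CCOCC2)oc2c1c(O)c(C)c1OC(C)(C)C=Cc12
A3 | alternative 1 | (3R,4S)-2,2-dimethyl-5,8-dioxo-3,4,5,8-tetrahydro-2H-chromene-3,4-diyl diacetate | O=C1C=CC(=O)C2=C1[C@H](OC(C)=O)[C@@H](OC(C)=O)C(C)(C)O2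
A4 | alternative 2 | (S)-3-hydroxy-5,8-dimethoxy-2,2-dimethylchroman-4-one | COc1ccc(OC)c2c1C(=O)[C@@H](O)C(C)(C)O2
A5 | alternative 2 | 2-(2-formyl-3,6-dimethoxyphenoxy)-2-methylpropanal | COc1ccc(OC)c(OC(C)(C)C=O)c1C=O
A6 | alternative 3 | (3R,4S)-5,8-dimethoxy-2,2-dimethylchroman-3,4-diol | COc1ccc(OC)c2c1[C@H](O)[C@@H](O)C(C)(C)O2
A7 | alternative 3 | 2-[(S)-hydroxy((R)-3,3-dimethyloxiran-2-yl)methyl]-3,6-dimethoxyphenol | COc1ccc(OC)c(O)c1[C@H](O)[C@H]1OC1(C)C
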